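**Retrosynthetic overview**
- The target is the 6-O-(4-methoxybenzoate) of 8α,9α-epoxy-jaeschkeanadiol; the ester is made last from the epoxy diol and 4-methoxybenzoyl chloride (anisole + oxalyl chloride), the 6α-hydroxyl by a hydroxyl-directed reduction of the 6-ketone.
- The hydroazulene (five- plus seven-membered ring) comes from a cis-decalin by a pinacol-type 1,2-shift of the ring-fusion bond: ring A contracts (6→5) while ring B expands (6→7), which fixes C5 and the trans ring fusion.
- The shift substrate is an all-cis triol monomesylate, made by directed dihydroxylation of a tertiary allylic alcohol that comes from isopropyl addition to an epoxy enone.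
- The bicyclic enone comes from 6-methylcyclohex-2-enone and isoprene monoxide by an enantioselective Pd-catalysed annulation, then oxidative 1,3-transposition and epoxidation of the ring B alkene.
- Ring order: ring A is bought, ring B (six) is annulated, then six/six becomes five/seven; the epoxide is set early, the ester last.

Assumption: daucane numbering is used for the final skeleton (C1 angular-methyl carbon, C4 isopropyl carbinol, C5 ring-fusion CH, C6 ester carbon, C8–C9 epoxide); α is the face of H-5, β the face of the C1 methyl; ring A carries the carbonyl of 1, ring B is the ring built in step 1.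
Assumption: the (S,S) ligand in step 1 is taken to give the (R) quaternary centre; if the sense is opposite, the (R,R) ligand is used.

**Step 1**
Reactants: 1 6-methylcyclohex-2-en-1-one; 2 2-methyl-2-vinyloxirane
Product: 4 (4aS,8aR)-6,8a-dimethyl-1,2,8,8a-tetrahydronaphthalen-4a(5H)-ol, via lithium alkoxide of hydroxy enone 3 (not isolated)
Conditions: LiN(iPr)2, THF, −78 °C; 2, Pd2(dba)3 (2.5 mol %), (S,S)-DACH-phenyl Trost ligand (7.5 mol %), −78 → 0 °C; then Et2Zn (3 equiv), 0 → 25 °C; H2O
Reagents that add atoms: none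
Why: Proposed new method: a Pd-catalysed enantioselective alkylation/umpolung-allylation (4+2) annulation in which the kinetic cross-conjugated lithium enolate of 1 attacks the unsubstituted terminus of the zwitterionic π-allylpalladium from 2 (the chiral diphosphine selects the enolate face and sets the quaternary carbon as R, giving 3), after which Et2Zn forms the zinc alkoxide, zerovalent palladium ionises it again and the resulting allylzinc adds through its CH2 terminus to the ring ketone to close ring B with the trisubstituted alkene in place; the closest known reaction types are the Tsuji–Trost asymmetric allylic alkylation of ketone enolates, 1,4-opening of vinyl epoxides by carbon nucleophiles and Pd/Et2Zn umpolung allylation of carbonyls with allylic alcohols, and the carbinol configuration of 4 is irrelevant because step 2 erases it.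

**Step 2**
Reactants: 4 (4aS,8aR)-6,8a-dimethyl-1,2,8,8a-tetrahydronaphthalen-4a(5H)-ol
Product: 5 (4aR)-4a,7-dimethyl-4,4a,5,8-tetrahydronaphthalen-2(3H)-one
Conditions: C5H5NH[CrO3Cl] (pyridinium chlorochromate), NaOAc, 4 Å sieves, CH2Cl2, 23 °C
Reagents that add atoms: none
Why: Dauben–Babler oxidative 1,3-transposition, in which the tertiary allylic chromate ester rearranges to the secondary allylic chromate and is oxidised to the enone, so either carbinol epimer of 4 gives 5 and no new stereocentre forms.

**Step 3**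
Reactants: 5 (4aR)-4a,7-dimethyl-4,4a,5,8-tetrahydronaphthalen-2(3H)-one
Product: 6 (4aR,6S,7R)-6,7-epoxy-4a,7-dimethyl-4,4a,5,6,7,8-hexahydronaphthalen-2(3H)-one
Conditions: mCPBA, NaHCO3, CH2Cl2, 0 °C
Reagents that add atoms: meta-chloroperoxybenzoic acid, OOC(=O)c1cccc(Cl)c1
Why: Prilezhaev epoxidation of the electron-rich trisubstituted ring B alkene (the enone alkene is deactivated), with the peracid approaching anti to the pseudo-axial angular methyl so that the epoxide oxygen ends trans to that methyl.

**Step 4**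
Reactants: 6 (4aR,6S,7R)-6,7-epoxy-4a,7-dimethyl-4,4a,5,6,7,8-hexahydronaphthalen-2(3H)-one
Product: 7 (2R,4aR,6S,7R)-6,7-epoxy-4a,7-dimethyl-2-(propan-2-yl)-2,3,4,4a,5,6,7,8-octahydronaphthalen-2-ol
Conditions: CeCl3 (1.5 equiv), iPrMgCl (1.4 equiv), THF, −78 °C; H2O
Reagents that add atoms: isopropylmagnesium chloride, CC(C)[Mg]Cl
Why: Imamoto-type 1,2-addition of the weakly basic organocerium reagent to the enone carbonyl from the face anti to the pseudo-axial angular methyl, which puts the new tertiary hydroxyl cis to that methyl (2R) and avoids γ-deprotonation with epoxide opening.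

**Step 5**
Reactants: 7 (2R,4aR,6S,7R)-6,7-epoxy-4a,7-dimethyl-2-(propan-2-yl)-2,3,4,4a,5,6,7,8-octahydronaphthalen-2-ol
Product: 9 (1S,2R,4aR,6S,7R,8aR)-6,7-epoxy-4a,7-dimethyl-2-(propan-2-yl)decahydronaphthalene-1,2,8a-triol, via osmate ester 8 (not isolated)
Conditions: OsO4 (1.05 equiv), TMEDA (1.1 equiv), CH2Cl2, −78 °C; then aq. Na2SO3, THF, 60 °C
Reagents that add atoms: osmium tetroxide, O=[Os](=O)(=O)=O; N,N,N′,N′-tetramethylethylenediamine, CN(C)CCN(C)C (held only in 8)
Why: Donohoe hydroxyl-directed dihydroxylation, in which the OsO4·TMEDA complex is hydrogen-bonded by the allylic tertiary hydroxyl and adds to the only alkene on that same face, giving the all-cis triol whose ring-fusion hydroxyl is cis to the angular methyl (cis-decalin).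

**Step 6**
Reactants: 9 (1S,2R,4aR,6S,7R,8aR)-6,7-epoxy-4a,7-dimethyl-2-(propan-2-yl)decahydronaphthalene-1,2,8a-triol
Product: 11 (1R,4R,5R,8R,9S)-8,9-epoxy-4-hydroxydaucan-6-one, via mesylate 10 (not isolated)
Conditions: MsCl (1.1 equiv), Et3N, CH2Cl2, −20 °C; then THF, KOtBu (2.1 equiv), −40 → 0 °C
Reagents that add atoms: methanesulfonyl chloride, CS(=O)(=O)Cl (held only in 10)
Why: Pinacol-type 1,2-shift of a cis-diol monosulfonate (decalin to hydroazulene), in which only the secondary hydroxyl is mesylated, the equatorial mesylate at C1 is antiperiplanar to the ring-fusion bond C8a–C4a in the chair with isopropyl equatorial, and that bond migrates to C1 with inversion while the C8a alkoxide becomes the ketone, giving the trans ring fusion (H-5 α) with the 4β-hydroxyl untouched; the base is used up, which limits retro-aldol opening.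

**Step 7**
Reactants: 11 (1R,4R,5R,8R,9S)-8,9-epoxy-4-hydroxydaucan-6-one
Product: 12 (1R,4R,5S,6S,8R,9S)-8,9-epoxydaucane-4,6-diol
Conditions: Me4NBH(OAc)3 (5 equiv), MeCN–AcOH (4:1), −30 °C
Reagents that add atoms: none
Why: Evans–Saksena reduction, in which the tertiary 4-hydroxyl exchanges onto boron and delivers hydride intramolecularly to the β-face of the C6 ketone, giving the 1,3-anti diol and hence the 6α (6S) alcohol.

**Step 8**
Reactants: 13 anisole
Product: 14 4-methoxybenzoyl chloride
Conditions: (COCl)2 (3 equiv), AlCl3 (1.1 equiv), CH2Cl2, 0 °C (anisole added last); cold dilute HCl; distil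
Reagents that add atoms: oxalyl chloride, O=C(Cl)C(Cl)=O
Why: Friedel–Crafts chlorocarbonylation with oxalyl chloride, para-selective on anisole, with loss of CO from the intermediate aryl oxalyl chloride.

**Step 9**
Reactants: 12 (1R,4R,5S,6S,8R,9S)-8,9-epoxydaucane-4,6-diol; 14 4-methoxybenzoyl chloride
Product: 15 (1R,4R,5S,6S,8R,9S)-8,9-epoxy-4-hydroxydaucan-6-yl 4-methoxybenzoate
Conditions: Et3N, DMAP (0.2 equiv), CH2Cl2, 0 → 23 °C
Reagents that add atoms: none
Why: DMAP-catalysed acylation of the secondary 6-hydroxyl only (the tertiary 4-hydroxyl is too hindered and the epoxide is inert to these basic conditions), with retention at C6.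

**Compound list**
1 | 6-methylcyclohex-2-en-1-one (racemic) | CC1CCC=CC1=O | starting material
2 | 2-methyl-2-vinyloxirane (isoprene monoxide, racemic) | CC1(C=C)CO1 | starting material
3 | (6R)-6-[(2E)-4-hydroxy-3-methylbut-2-en-1-yl]-6-methylcyclohex-2-en-1-one (lithium alkoxide in the flask) | C[C@]1(C/C=C(\C)CO)CCC=CC1=O | intermediate
4 | (4aS,8aR)-6,8a-dimethyl-1,2,8,8a-tetrahydronaphthalen-4a(5H)-ol (hydroxyl cis to the angular methyl; the 4a-epimer serves equally) | C[C@]12CCC=C[C@@]1(O)CC(C)=CC2 | intermediate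
5 | (4aR)-4a,7-dimethyl-4,4a,5,8-tetrahydronaphthalen-2(3H)-one | O=C1CC[C@]2(C)CC=C(C)CC2=C1 | intermediate
6 | (4aR,6S,7R)-6,7-epoxy-4a,7-dimethyl-4,4a,5,6,7,8-hexahydronaphthalen-2(3H)-one (epoxide trans to the angular methyl) | O=C1CC[C@]2(C)C[C@@H]3O[C@]3(C)CC2=C1 | intermediate
7 | (2R,4aR,6S,7R)-6,7-epoxy-4a,7-dimethyl-2-(propan-2-yl)-2,3,4,4a,5,6,7,8-octahydronaphthalen-2-ol (hydroxyl cis to the angular methyl) | CC(C)[C@]1(O)CC[C@]2(C)C[C@@H]3O[C@]3(C)CC2=C1 | intermediate
8 | cyclic osmate ester of 9 through O-1 and O-8a (hexavalent osmium, two oxo ligands, TMEDA bound to osmium) | CC(C)[C@]1(O)CC[C@]2(C)C[C@@H]3O[C@]3(C)C[C@@]24O[Os-2]5(=O)(=O)(O[C@@H]14)[N+](C)(C)CC[N+]5(C)C | intermediate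
9 | (1S,2R,4aR,6S,7R,8aR)-6,7-epoxy-4a,7-dimethyl-2-(propan-2-yl)decahydronaphthalene-1,2,8a-triol (three hydroxyls and the 4a-methyl on one face, epoxide oxygen on the other) | CC(C)[C@]1(O)CC[C@]2(C)C[C@@H]3O[C@]3(C)C[C@]2(O)[C@H]1O | intermediate
10 | (1S,2R,4aR,6S,7R,8aR)-6,7-epoxy-2,8a-dihydroxy-4a,7-dimethyl-2-(propan-2-yl)decahydronaphthalen-1-yl methanesulfonate | CC(C)[C@]1(O)CC[C@]2(C)C[C@@H]3O[C@]3(C)C[C@]2(O)[C@H]1OS(C)(=O)=O | intermediate
11 | (1R,4R,5R,8R,9S)-8,9-epoxy-4-hydroxydaucan-6-one (4β-hydroxy-8α,9α-epoxy, trans-fused) | O=C1C[C@@]2(C)O[C@H]2C[C@@]2(C)CC[C@@](O)(C(C)C)[C@H]12 | intermediate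
12 | (1R,4R,5S,6S,8R,9S)-8,9-epoxydaucane-4,6-diol (8α,9α-epoxy-jaeschkeanadiol) | O[C@H]1C[C@@]2(C)O[C@H]2C[C@@]2(C)CC[C@@](O)(C(C)C)[C@H]12 | intermediate
13 | anisole | COc1ccccc1 | starting material
14 | 4-methoxybenzoyl chloride | COc1ccc(cc1)C(Cl)=O | intermediate
15 | (1R,4R,5S,6S,8R,9S)-8,9-epoxy-4-hydroxydaucan-6-yl 4-methoxybenzoate | COc1ccc(C(=O)O[C@H]2C[C@@]3(C)O[C@H]3C[C@@]3(C)CC[C@@](O)(C(C)C)[C@H]23)cc1 | target

**Totals**
Total steps: 9. Longest linear sequence: 8 (steps 1–7 and 9; step 8 is a one-step side branch).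

**Steps most likely to fail**

Step 1 (the proposed annulation). The enolate alkylation may give low ee or the branched regioisomer, or the zinc-mediated ring closure may stall at 3. The fallback uses known chemistry, sets out from 1 and comes back at 4. The lithium enolate of 1 (LiN(iPr)2, TMEDA) is O-acylated with allyl chloroformate to prop-2-en-1-yl 2-methylcyclohexa-1,5-dien-1-yl carbonate F1. Decarboxylative asymmetric allylic alkylation with Pd2(dba)3 and (R)-t-BuPHOX gives (6R)-6-methyl-6-(prop-2-en-1-yl)cyclohex-2-en-1-one F2. 2-Methylallylmagnesium chloride with CeCl3 adds to the carbonyl to give (6R)-6-methyl-1-(2-methylprop-2-en-1-yl)-6-(prop-2-en-1-yl)cyclohex-2-en-1-ol F3 (either carbinol epimer serves). Ring-closing metathesis with the second-generation Grubbs catalyst then closes ring B to 4.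

Step 5 (directed dihydroxylation). The face syn to the hydroxyl also carries the angular methyl next to the alkene, so osmylation may be slow or go to the other face. The fallback sets out from 7 and comes back at 11, tying the nitrogen and oxygen donors to the C2 oxygen so that delivery to that face is intramolecular. Trichloroacetyl isocyanate gives the N-(trichloroacetyl)carbamate F4, which K2CO3 in MeOH cleaves in the same flask to the primary carbamate F5. t-BuOCl and NaOH form the N-chlorocarbamate F6, and K2OsO2(OH)4 (4 mol %) effects tethered aminohydroxylation to the oxazolidinone F7 (N on C1, hydroxyl on C8a). Ba(OH)2 in aqueous dioxane gives the amino diol F8. NaNO2 in aqueous AcOH at 0 °C (Tiffeneau–Demjanov deamination) then drives the same ring-fusion-bond shift from the equatorial diazonium and gives 11.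

Step 6 (the 1,2-shift). The C2 alkoxide can push the C2–C3 bond instead (ring contraction to an acyl hydrindane), and the β-hydroxy ketone can open by retro-aldol under base. The fallback sets out from 7, runs through the carbamate F5 and the oxazolidinone F7 described above, and comes back at 11. N2O4 with NaOAc in CH2Cl2 at −40 °C gives the N-nitroso oxazolidinone F9. LiOEt in EtOH–THF at −20 °C opens the nitrosocarbamate (Newman-type nitrosooxazolidinone ring enlargement); the C1 diazonium leaves with the 1,2-shift pushed only by the free C8a hydroxyl, because the C2 oxygen is held as the ethyl carbonate F10. K2CO3 in MeOH then frees the 4-hydroxyl to give 11.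

**Further compounds**
F1 | step 1 | prop-2-en-1-yl 2-methylcyclohexa-1,5-dien-1-yl carbonate | CC1=C(OC(=O)OCC=C)C=CCC1
F2 | step 1 | (6R)-6-methyl-6-(prop-2-en-1-yl)cyclohex-2-en-1-one | C[C@]1(CC=C)CCC=CC1=O
F3 | step 1 | (6R)-6-methyl-1-(2-methylprop-2-en-1-yl)-6-(prop-2-en-1-yl)cyclohex-2-en-1-ol (both carbinol epimers) | C[C@]1(CC=C)CCC=CC1(O)CC(C)=C
F4 | step 5 | N-(trichloroacetyl)carbamate of 7 at O-2 (not isolated) | CC(C)[C@]1(OC(=O)NC(=O)C(Cl)(Cl)Cl)CC[C@]2(C)C[C@@H]3O[C@]3(C)CC2=C1
F5 | step 5 | primary carbamate of 7 at O-2 | CC(C)[C@]1(OC(N)=O)CC[C@]2(C)C[C@@H]3O[C@]3(C)CC2=C1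
F6 | step 5 | N-chlorocarbamate of 7 at O-2 (not isolated) | CC(C)[C@]1(OC(=O)NCl)CC[C@]2(C)C[C@@H]3O[C@]3(C)CC2=C1
F7 | step 5 | oxazolidinone bridging O-2 and N-1 of the decalin with free 8a-hydroxyl (all on the face of the angular methyl) | CC(C)[C@]12CC[C@]3(C)C[C@@H]4O[C@]4(C)C[C@]3(O)[C@H]1NC(=O)O2
F8 | step 5 | 1-amino analogue of triol 9 (amino group in place of the 1-hydroxyl, same configuration) | CC(C)[C@]1(O)CC[C@]2(C)C[C@@H]3O[C@]3(C)C[C@]2(O)[C@H]1N
F9 | step 6 | N-nitroso derivative of oxazolidinone F7 | CC(C)[C@]12CC[C@]3(C)C[C@@H]4O[C@]4(C)C[C@]3(O)[C@H]1N(N=O)C(=O)O2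
F10 | step 6 | ethyl carbonate of 11 at O-4 | O=C1C[C@@]2(C)O[C@H]2C[C@@]2(C)CC[C@@](OC(=O)OCC)(C(C)C)[C@H]12
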